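A one-step world has no fork: a substrate molecule has one way out, to target, and once the substrate has gone, the fraction of the charge found as target is the same whatever was charged. Our flasks have a fork, since a substrate molecule may also meet a second one and leave as self-condensation product. So we follow one molecule and ask for its loss odds, the fraction of the charge lost divided by the fraction kept as target, which is the inverse of a selectivity factor.

| setting | east | north-west | Tuesday's | Sunday's | Monday's | Saturday's |
|---|---|---|---|---|---|---|
| substrate | 0.65 M | 2.3 M | 0.50 M | 0.60 M | 2.0 M | 1.0 M |
| remark | run made earlier | run made earlier |  |  |  |  |
| time |  |  | 80 min | 80 min | 80 min | 80 min |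

| run | time / min | target / % |
|---|---|---|
| east | 12.0 | 80.8 |
| east | 25.0 | 82.3 |
| east | 30.0 | 81.8 |
| east | 50.0 | 81.3 |
| east | 60.0 | 79.7 |
| east | 80.0 | 78.3 |
| north-west | 12.0 | 40.4 |
| north-west | 25.0 | 39.7 |
| north-west | 30.0 | 40.4 |
| north-west | 50.0 | 38.6 |
| north-west | 60.0 | 39.6 |
| north-west | 80.0 | 40.1 |

(scatter of a reading: 1 percentage point)

1. ranking by amount of target, in percent of the substrate charged, from high to low, at 80 min (Tuesday's / Sunday's / Monday's / Saturday's)
2. the amount of target, in percent of the substrate charged of the flask you put first, at 80 min
3. the amount of target, in percent of the substrate charged of the flask you put last, at 80 min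

- in percentages every species weighs as the substrate in it: one self-condensation product counts as two
- reactions considered so far: substrate -> target; target -> over-reaction product; 2 substrate -> self-condensation product

East sags by 4 percentage points between 25.0 min and 80.0 min, and north-west scatters around a level, so we take the mean of the six readings of each run: 80.7% and 39.8% of the charge, which are loss odds of 0.239 and 1.51.

The bench rule of thumb says that a second-order step competing with a first-order one gives loss odds proportional to the charge. Applied honestly to north-west, it takes east's odds to 0.846 and target to 54.2%, well above the reading. That is the border of the rule: the charges stand in the ratio 3.54, but the odds stand in the ratio 6.32.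

So we keep the slope instead and define the fork exponent, the logarithm of the odds ratio divided by the logarithm of the charge ratio, 1.46, a reading that carries the scatter of 1 point, and larger than the rule's one. Carried from east, it gives us 86.0% for Tuesday's and 44.8% for Monday's, with the flasks ranked by rising charge.

The forecast ranks Tuesday's > Sunday's > Saturday's > Monday's, with 84% (81.5% to 86.5%) and 45% (42.5% to 49%), on the ground that “Selectivity therefore falls more steeply with concentration”. Its order is ours, and its top stands 2 points below our figure.

The flasks give Tuesday's > Sunday's > Saturday's > Monday's, with 85.8% for Tuesday's and 43.6% for Monday's.

    substrate → target, rate k1*[substrate]/(1 + ([substrate]/sat1)) (7.59 mM, k = 19.7 min⁻¹)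
    target → over-reaction product (k = 2.39 × 10⁻⁴ min⁻¹)
    2 substrate → self-condensation product (k = 0.140 M⁻¹ min⁻¹)

At the start of Monday's flask, substrate goes into target at 0.13 of the rate at which it goes into self-condensation product, and at 80.0 min that flask holds 55.6% of self-condensation product against 43.6% of target. Monday's loss odds stand at 1.29, and the fork exponent carries them down to a reckoned 62.0% of target for a neighbour of Monday's charged with 1.2 M, a flask that stands at 61.0%.

The data come from a simulation on assumed constants; noise was put on by code.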